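Ring atoms are labelled C1–C11 in their order in the target SMILES (C9 = C=O, C8 = CH2, C7 = CH–CH3). The doubly bridged cyclobutane is forged by a transannular crossed [2+2] photocycloaddition of a ten-membered 1,5-dien-3-one, which by the rule of five gives the ketone ring one carbon short, as a bicyclo[2.1.1]hexan-2-one. The key step enlarges it: C9 is flanked by the non-enolisable cyclobutane bridgehead C10 and by C7, so the silyl enol ether forms only toward C7; dichlorocarbene addition and electrocyclic opening of the fused cyclopropane insert C8, giving the six-membered ring C5–C6–C7–C8–C9–C10 as an α-chloro enone; hydrogenation then sets C7. The macrocycle comes from (R)-glyceraldehyde acetonide.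

Key step: step 17

Remark: the other labels are C1 (CH–O-angeloyl), C2 (CH–O-isovaleryl), C3 (CH–OH), C4 (CMe2), C5/C6/C10/C11 (cyclobutane; C11 carries CH3); the same labels are used for these carbons in the open-chain precursors. The carbinol configuration at C9 in 13–15 and the cyclopropane face in 26 are of no consequence, because these centres are erased later.

Step 1
Reactants: 1 (R)-2,2-dimethyl-1,3-dioxolane-4-carbaldehyde; 2 1-bromo-3-methylbut-2-ene
Product: 3 (S)-1-[(R)-2,2-dimethyl-1,3-dioxolan-4-yl]-2,2-dimethylbut-3-en-1-ol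
Conditions: In powder, DMF, 0 °C to rt
Reagents that add atoms: none
Why: Barbier-type indium allylation in which the prenylindium reacts at its γ-carbon through a six-membered transition state (creating quaternary C4), and Felkin–Anh addition anti to the dioxolane C–O bond should give the 2,3-anti carbinol C3.

Step 2
Reactants: 3 (S)-1-[(R)-2,2-dimethyl-1,3-dioxolan-4-yl]-2,2-dimethylbut-3-en-1-ol
Product: 4 tert-butyl{[(S)-1-[(R)-2,2-dimethyl-1,3-dioxolan-4-yl]-2,2-dimethylbut-3-en-1-yl]oxy}dimethylsilane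
Conditions: TBSOTf, 2,6-lutidine, CH2Cl2, 0 °C
Reagents that add atoms: tert-butyldimethylsilyl trifluoromethanesulfonate CC(C)(C)[Si](C)(C)OS(=O)(=O)C(F)(F)F
Why: O-silylation of the hindered neopentyl alcohol with the silyl triflate, which masks the C3 hydroxyl until the last step; no stereocentre is touched.

Step 3
Reactants: 4 tert-butyl{[(S)-1-[(R)-2,2-dimethyl-1,3-dioxolan-4-yl]-2,2-dimethylbut-3-en-1-yl]oxy}dimethylsilane
Product: 6 (S)-3-[(tert-butyldimethylsilyl)oxy]-3-[(R)-2,2-dimethyl-1,3-dioxolan-4-yl]-2,2-dimethylpropanal, via ozonide 5 (not isolated)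
Conditions: O3, CH2Cl2, −78 °C; then PPh3, −78 °C to rt
Reagents that add atoms: ozone [O-][O+]=O
Why: Ozonolysis of the only C=C bond (1,3-dipolar cycloaddition and cycloreversion to the ozonide, then reduction) gives the non-enolisable aldehyde C5 without touching a stereocentre.

Step 4
Reactants: 6 (S)-3-[(tert-butyldimethylsilyl)oxy]-3-[(R)-2,2-dimethyl-1,3-dioxolan-4-yl]-2,2-dimethylpropanal; 7 2-(triphenyl-λ5-phosphanylidene)acetaldehyde
Product: 8 (S,E)-5-[(tert-butyldimethylsilyl)oxy]-5-[(R)-2,2-dimethyl-1,3-dioxolan-4-yl]-4,4-dimethylpent-2-enal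
Conditions: toluene, 90 °C
Reagents that add atoms: none
Why: Wittig olefination with the stabilised formylmethylene ylide should give the (E)-enal (C5=C10 with C9 as aldehyde); no stereocentre is formed.

Step 5
Reactants: 9 (R)-but-3-yn-2-ol
Product: 11 (R)-pent-3-yn-2-ol, via dilithium alkoxide acetylide 10 (not isolated)
Conditions: n-BuLi (2.1 equiv), THF, −78 to 0 °C; then MeI, DMPU, 0 °C to rt
Reagents that add atoms: iodomethane CI
Why: Double deprotonation followed by C-methylation of the more nucleophilic acetylide terminus installs the methyl group that becomes the C11 methyl; the carbinol centre is not involved.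

Step 6
Reactants: 11 (R)-pent-3-yn-2-ol
Product: 12 (R)-pent-3-yn-2-yl methanesulfonate
Conditions: MsCl, Et3N, CH2Cl2, −40 °C
Reagents that add atoms: methanesulfonyl chloride CS(=O)(=O)Cl
Why: O-sulfonylation with retention gives the propargylic mesylate needed for the Marshall propargylation.

Step 7
Reactants: 8 (S,E)-5-[(tert-butyldimethylsilyl)oxy]-5-[(R)-2,2-dimethyl-1,3-dioxolan-4-yl]-4,4-dimethylpent-2-enal; 12 (R)-pent-3-yn-2-yl methanesulfonate
Product: 13 (4S,5R,6E,9S)-9-[(tert-butyldimethylsilyl)oxy]-9-[(R)-2,2-dimethyl-1,3-dioxolan-4-yl]-4,8,8-trimethylnon-6-en-2-yn-5-ol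
Conditions: Pd(OAc)2 (5 mol %), PPh3 (5 mol %), InI, THF–HMPA (3:1), rt
Reagents that add atoms: none
Why: Marshall propargylation, in which Pd(0) displaces the mesylate anti (SN2′), transmetalation gives an allenylindium and its SE2′ 1,2-addition to the enal through a cyclic transition state forms C7–C9 with net inversion at the mesylate carbon (this sets C7, the later steering centre) and the carbinol anti to the methyl group.

Step 8
Reactants: 13 (4S,5R,6E,9S)-9-[(tert-butyldimethylsilyl)oxy]-9-[(R)-2,2-dimethyl-1,3-dioxolan-4-yl]-4,8,8-trimethylnon-6-en-2-yn-5-ol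
Product: 15 (2E,4S,5R,6E,9S)-9-[(tert-butyldimethylsilyl)oxy]-9-[(R)-2,2-dimethyl-1,3-dioxolan-4-yl]-2-iodo-4,8,8-trimethylnona-2,6-dien-5-ol, via bis(zirconocene) intermediate 14 (not isolated)
Conditions: Cp2Zr(H)Cl (3 equiv), THF, rt to 50 °C; then I2, 0 °C
Reagents that add atoms: iodine II
Why: Syn hydrozirconation with the Schwartz reagent places zirconium on the less hindered, methyl-bearing alkyne carbon C11 after equilibration, and iodinolysis with retention fixes the (E)-vinyl iodide (iodine trans to C7).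

Step 9
Reactants: 15 (2E,4S,5R,6E,9S)-9-[(tert-butyldimethylsilyl)oxy]-9-[(R)-2,2-dimethyl-1,3-dioxolan-4-yl]-2-iodo-4,8,8-trimethylnona-2,6-dien-5-ol
Product: 16 (2E,4S,6E,9S)-9-[(tert-butyldimethylsilyl)oxy]-9-[(R)-2,2-dimethyl-1,3-dioxolan-4-yl]-2-iodo-4,8,8-trimethylnona-2,6-dien-5-one
Conditions: Dess–Martin periodinane, NaHCO3, CH2Cl2, 0 °C to rt
Reagents that add atoms: none
Why: Dess–Martin oxidation of the allylic alcohol under buffered, non-basic conditions gives the (E)-enone chromophore (C9) and should leave the α-stereocentre C7 intact.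

Step 10
Reactants: 16 (2E,4S,6E,9S)-9-[(tert-butyldimethylsilyl)oxy]-9-[(R)-2,2-dimethyl-1,3-dioxolan-4-yl]-2-iodo-4,8,8-trimethylnona-2,6-dien-5-one
Product: 17 (2R,3S,5E,8S,9E)-3-[(tert-butyldimethylsilyl)oxy]-1,2-dihydroxy-10-iodo-4,4,8-trimethylundeca-5,9-dien-7-one
Conditions: CuCl2·2H2O, MeCN, 0 °C to rt
Reagents that add atoms: none
Why: Lewis-acid-mediated hydrolysis selective for the terminal isopropylidene acetal; the hindered secondary TBS ether should survive.

Step 11
Reactants: 17 (2R,3S,5E,8S,9E)-3-[(tert-butyldimethylsilyl)oxy]-1,2-dihydroxy-10-iodo-4,4,8-trimethylundeca-5,9-dien-7-one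
Product: 18 (2R,3S,5E,8S,9E)-3-[(tert-butyldimethylsilyl)oxy]-2-hydroxy-10-iodo-4,4,8-trimethyl-1-[(triethylsilyl)oxy]undeca-5,9-dien-7-one
Conditions: TESCl, imidazole, CH2Cl2, −30 °C
Reagents that add atoms: chlorotriethylsilane CC[Si](Cl)(CC)CC
Why: Selective silylation of the primary hydroxyl (C1) differentiates it from the secondary C2 hydroxyl.

Step 12
Reactants: 18 (2R,3S,5E,8S,9E)-3-[(tert-butyldimethylsilyl)oxy]-2-hydroxy-10-iodo-4,4,8-trimethyl-1-[(triethylsilyl)oxy]undeca-5,9-dien-7-one; 19 3-methylbutanoyl chloride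
Product: 20 (2R,3S,5E,8S,9E)-3-[(tert-butyldimethylsilyl)oxy]-10-iodo-4,4,8-trimethyl-7-oxo-1-[(triethylsilyl)oxy]undeca-5,9-dien-2-yl 3-methylbutanoate
Conditions: pyridine, DMAP (cat.), CH2Cl2, 0 °C
Reagents that add atoms: none
Why: Acylation of the only free hydroxyl installs the C2 isovalerate of the target early, so that the three oxygens never need to be told apart later.

Step 13
Reactants: 20 (2R,3S,5E,8S,9E)-3-[(tert-butyldimethylsilyl)oxy]-10-iodo-4,4,8-trimethyl-7-oxo-1-[(triethylsilyl)oxy]undeca-5,9-dien-2-yl 3-methylbutanoate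
Product: 22 (2S,3S,5E,8S,9E)-3-[(tert-butyldimethylsilyl)oxy]-10-iodo-4,4,8-trimethyl-1,7-dioxoundeca-5,9-dien-2-yl 3-methylbutanoate, via alkoxysulfonium chloride 21 (not isolated)
Conditions: (COCl)2, DMSO, CH2Cl2, −78 to −40 °C; then i-Pr2NEt, −78 to 0 °C
Reagents that add atoms: none
Why: Under Swern conditions the primary triethylsilyl ether is cleaved by the chlorosulfonium electrophile and oxidised in the same flask to the C1 aldehyde, while the secondary TBS ether and the ester are inert.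

Step 14
Reactants: 22 (2S,3S,5E,8S,9E)-3-[(tert-butyldimethylsilyl)oxy]-10-iodo-4,4,8-trimethyl-1,7-dioxoundeca-5,9-dien-2-yl 3-methylbutanoate
Product: 23 (2E,5S,6R,7S,8E,10S)-5-[(tert-butyldimethylsilyl)oxy]-7-hydroxy-4,4,8,10-tetramethyl-1-oxocyclodeca-2,8-dien-6-yl 3-methylbutanoate (locants of the cyclodecadienone)
Conditions: CrCl2, NiCl2 (cat.), chiral (4-isopropyl-4,5-dihydrooxazol-2-yl)aryl sulfonamide ligand, Et3N, THF, 2 mM, rt
Reagents that add atoms: none
Why: Intramolecular Nozaki–Hiyama–Kishi coupling of the vinyl iodide (C11) with the aldehyde (C1) closes the ten-membered ring with retention of alkene geometry, and the chiral chromium ligand (enantiomer chosen for this purpose) is relied on to deliver the C1 carbinol syn to the C2 acyloxy group against the modest Felkin preference.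

Step 15
Reactants: 23 (2E,5S,6R,7S,8E,10S)-5-[(tert-butyldimethylsilyl)oxy]-7-hydroxy-4,4,8,10-tetramethyl-1-oxocyclodeca-2,8-dien-6-yl 3-methylbutanoate
Product: 24 5-[(tert-butyldimethylsilyl)oxy]-3-hydroxy-2,6,6,10-tetramethyl-9-oxotricyclo[5.3.0.0^{2,8}]decan-4-yl 3-methylbutanoate (C8-nor ketone; C7 methyl syn to C5–H)
Conditions: hν (350 nm), MeCN (degassed, 2 mM), rt
Reagents that add atoms: none
Why: Transannular enone–alkene [2+2] photocycloaddition of the hexa-1,5-dien-3-one unit, in which the triplet enone bonds through its β-carbon C5 to C6 (five-membered ring first, rule of five) and the 1,4-diradical closes C10–C11 to the crossed bicyclo[2.1.1]hexan-2-one; the two ring tethers fix the relative configuration of C5, C6, C10 and C11, and allylic 1,3-strain between the C7 substituents and the C11 methyl should hold the enone on the one alkene face that gives the required sense of the cage (C7 methyl syn to C5).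

Step 16
Reactants: 24 5-[(tert-butyldimethylsilyl)oxy]-3-hydroxy-2,6,6,10-tetramethyl-9-oxotricyclo[5.3.0.0^{2,8}]decan-4-yl 3-methylbutanoate
Product: 25 5-[(tert-butyldimethylsilyl)oxy]-2,6,6,10-tetramethyl-3,9-bis[(trimethylsilyl)oxy]tricyclo[5.3.0.0^{2,8}]dec-9-en-4-yl 3-methylbutanoate
Conditions: TMSOTf, Et3N, CH2Cl2, 0 °C to rt
Reagents that add atoms: trimethylsilyl trifluoromethanesulfonate C[Si](C)(C)OS(=O)(=O)C(F)(F)F
Why: Soft enolisation gives the only possible silyl enol ether (C9=C7), because C10 is a bridgehead, and silylates the C1 hydroxyl in passing; the C7 centre becomes sp2.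

Step 17
Reactants: 25 5-[(tert-butyldimethylsilyl)oxy]-2,6,6,10-tetramethyl-3,9-bis[(trimethylsilyl)oxy]tricyclo[5.3.0.0^{2,8}]dec-9-en-4-yl 3-methylbutanoate
Product: 27 5-[(tert-butyldimethylsilyl)oxy]-10-chloro-3-hydroxy-2,6,6,11-tetramethyl-9-oxotricyclo[5.4.0.0^{2,8}]undec-10-en-4-yl 3-methylbutanoate, via dichlorocyclopropane 26 (not isolated)
Conditions: Cl3CCO2Na, DME, 85 °C; then 1 M HCl (work-up)
Reagents that add atoms: sodium trichloroacetate [Na+].[O-]C(=O)C(Cl)(Cl)Cl
Why: Dichlorocarbene, released by decarboxylation of the trichloroacetate, adds in a [2+1] fashion to the electron-rich enol ether C7=C9 from the face of C5–H; the resulting 1-siloxy-2,2-dichlorocyclopropane loses the chloride that is syn to the ring while the shared bond C7–C9 opens in a disrotatory 2π-electrocyclic reaction to a 2-siloxyallyl cation, which is desilylated by chloride. The closest known reaction type is the dihalocarbene one-carbon ring expansion of cyclic silyl enol ethers to 2-halocycloalk-2-enones. The only ring closed is the transient cyclopropane (cheletropic [2+1] addition); the ring C5–C6–C7–C8–C9–C10 arises because the five-membered ring C5–C6–C7–C9–C10 takes up C8 when the C7–C9 bond breaks, driven by release of cyclopropane strain. No stereocentre is created in 27, since C7 is sp2; the two cyclopropane centres of 26 follow from approach anti to the C11 methyl and are erased. The step needs regioselectivity (C8 between C9 and C7, not between C9 and C10) and chemoselectivity: the first is secured by the bridgehead position of C10, which allows only the C7 enol ether, and by the fact that only the cyclopropane bond opposite the CCl2 carbon can open; the second by the nucleophilicity of the enol ether toward the electrophilic carbene, the ester and silyl ethers being inert.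

Step 18
Reactants: 27 5-[(tert-butyldimethylsilyl)oxy]-10-chloro-3-hydroxy-2,6,6,11-tetramethyl-9-oxotricyclo[5.4.0.0^{2,8}]undec-10-en-4-yl 3-methylbutanoate
Product: 28 5-[(tert-butyldimethylsilyl)oxy]-3-hydroxy-2,6,6,11-tetramethyl-9-oxotricyclo[5.4.0.0^{2,8}]undecan-4-yl 3-methylbutanoate
Conditions: H2 (3 atm), Pd/C, Et3N, EtOAc, rt
Reagents that add atoms: none
Why: Catalytic hydrogenolysis of the vinylic C–Cl bond and syn hydrogenation of the enone C=C, where hydrogen should reach C7 from the face of the C5–H bridge (anti to the overhanging C11 methyl, as in the hydrogenation of verbenone to cis-verbanone), which places the C7 methyl syn to C11 as in the target.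

Step 19
Reactants: 28 5-[(tert-butyldimethylsilyl)oxy]-3-hydroxy-2,6,6,11-tetramethyl-9-oxotricyclo[5.4.0.0^{2,8}]undecan-4-yl 3-methylbutanoate; 29 angelic acid
Product: 31 5-[(tert-butyldimethylsilyl)oxy]-2,6,6,11-tetramethyl-4-[(3-methylbutanoyl)oxy]-9-oxotricyclo[5.4.0.0^{2,8}]undecan-3-yl (Z)-2-methylbut-2-enoate, via mixed anhydride 30 (not isolated)
Conditions: 2,4,6-Cl3C6H2COCl, Et3N, toluene, rt; then 28, 80 °C
Reagents that add atoms: none
Why: Yamaguchi-type acylation through the 2,4,6-trichlorobenzoyl mixed anhydride without a nucleophilic catalyst should esterify the hindered C1 alcohol without Z-to-E isomerisation of the angelate.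

Step 20
Reactants: 31 5-[(tert-butyldimethylsilyl)oxy]-2,6,6,11-tetramethyl-4-[(3-methylbutanoyl)oxy]-9-oxotricyclo[5.4.0.0^{2,8}]undecan-3-yl (Z)-2-methylbut-2-enoate
Product: 32 CNP0323312.1
Conditions: HF·pyridine, pyridine, THF, 0 °C to rt
Reagents that add atoms: none
Why: Fluoride-mediated cleavage of the TBS ether under weakly acidic conditions frees the C3 hydroxyl while avoiding migration of the neighbouring isovaleryl group and isomerisation of the angelate.

Compound list
1 | (R)-2,2-dimethyl-1,3-dioxolane-4-carbaldehyde ((R)-glyceraldehyde acetonide) | CC1(C)OC[C@@H](O1)C=O | starting material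
2 | 1-bromo-3-methylbut-2-ene (prenyl bromide) | CC(C)=CCBr | starting material
3 | (S)-1-[(R)-2,2-dimethyl-1,3-dioxolan-4-yl]-2,2-dimethylbut-3-en-1-ol | CC1(C)OC[C@@H](O1)[C@@H](O)C(C)(C)C=C | intermediate
4 | tert-butyl{[(S)-1-[(R)-2,2-dimethyl-1,3-dioxolan-4-yl]-2,2-dimethylbut-3-en-1-yl]oxy}dimethylsilane | CC1(C)OC[C@@H](O1)[C@@H](O[Si](C)(C)C(C)(C)C)C(C)(C)C=C | intermediate
5 | ozonide (3-substituted 1,2,4-trioxolane) of 4 | CC1(C)OC[C@@H](O1)[C@@H](O[Si](C)(C)C(C)(C)C)C(C)(C)C1OCOO1 | intermediate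
6 | (S)-3-[(tert-butyldimethylsilyl)oxy]-3-[(R)-2,2-dimethyl-1,3-dioxolan-4-yl]-2,2-dimethylpropanal | CC1(C)OC[C@@H](O1)[C@@H](O[Si](C)(C)C(C)(C)C)C(C)(C)C=O | intermediate
7 | 2-(triphenyl-λ5-phosphanylidene)acetaldehyde | O=CC=P(c1ccccc1)(c1ccccc1)c1ccccc1 | starting material
8 | (S,E)-5-[(tert-butyldimethylsilyl)oxy]-5-[(R)-2,2-dimethyl-1,3-dioxolan-4-yl]-4,4-dimethylpent-2-enal | CC1(C)OC[C@@H](O1)[C@@H](O[Si](C)(C)C(C)(C)C)C(C)(C)/C=C/C=O | intermediate
9 | (R)-but-3-yn-2-ol | O[C@H](C)C#C | starting material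
10 | dilithium alkoxide acetylide of 9 | [Li+].[Li+].[O-][C@H](C)C#[C-] | intermediate
11 | (R)-pent-3-yn-2-ol | O[C@H](C)C#CC | intermediate
12 | (R)-pent-3-yn-2-yl methanesulfonate | CS(=O)(=O)O[C@H](C)C#CC | intermediate
13 | (4S,5R,6E,9S)-9-[(tert-butyldimethylsilyl)oxy]-9-[(R)-2,2-dimethyl-1,3-dioxolan-4-yl]-4,8,8-trimethylnon-6-en-2-yn-5-ol | CC1(C)OC[C@@H](O1)[C@@H](O[Si](C)(C)C(C)(C)C)C(C)(C)/C=C/[C@@H](O)[C@@H](C)C#CC | intermediate
14 | C,O-bis(chlorozirconocene) derivative of 13 (alkenylzirconium at C11, cyclopentadienyl ligands drawn σ-bonded) | CC1(C)OC[C@@H](O1)[C@@H](O[Si](C)(C)C(C)(C)C)C(C)(C)/C=C/[C@@H](O[Zr](Cl)(C1C=CC=C1)C1C=CC=C1)[C@@H](C)/C=C(/[Zr](Cl)(C1C=CC=C1)C1C=CC=C1)C | intermediate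
15 | (2E,4S,5R,6E,9S)-9-[(tert-butyldimethylsilyl)oxy]-9-[(R)-2,2-dimethyl-1,3-dioxolan-4-yl]-2-iodo-4,8,8-trimethylnona-2,6-dien-5-ol | CC1(C)OC[C@@H](O1)[C@@H](O[Si](C)(C)C(C)(C)C)C(C)(C)/C=C/[C@@H](O)[C@@H](C)/C=C(/I)C | intermediate
16 | (2E,4S,6E,9S)-9-[(tert-butyldimethylsilyl)oxy]-9-[(R)-2,2-dimethyl-1,3-dioxolan-4-yl]-2-iodo-4,8,8-trimethylnona-2,6-dien-5-one | CC1(C)OC[C@@H](O1)[C@@H](O[Si](C)(C)C(C)(C)C)C(C)(C)/C=C/C(=O)[C@@H](C)/C=C(/I)C | intermediate
17 | (2R,3S,5E,8S,9E)-3-[(tert-butyldimethylsilyl)oxy]-1,2-dihydroxy-10-iodo-4,4,8-trimethylundeca-5,9-dien-7-one | OC[C@@H](O)[C@@H](O[Si](C)(C)C(C)(C)C)C(C)(C)/C=C/C(=O)[C@@H](C)/C=C(/I)C | intermediate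
18 | (2R,3S,5E,8S,9E)-3-[(tert-butyldimethylsilyl)oxy]-2-hydroxy-10-iodo-4,4,8-trimethyl-1-[(triethylsilyl)oxy]undeca-5,9-dien-7-one | CC[Si](CC)(CC)OC[C@@H](O)[C@@H](O[Si](C)(C)C(C)(C)C)C(C)(C)/C=C/C(=O)[C@@H](C)/C=C(/I)C | intermediate
19 | 3-methylbutanoyl chloride (isovaleryl chloride) | CC(C)CC(=O)Cl | starting material
20 | (2R,3S,5E,8S,9E)-3-[(tert-butyldimethylsilyl)oxy]-10-iodo-4,4,8-trimethyl-7-oxo-1-[(triethylsilyl)oxy]undeca-5,9-dien-2-yl 3-methylbutanoate | CC[Si](CC)(CC)OC[C@@H](OC(=O)CC(C)C)[C@@H](O[Si](C)(C)C(C)(C)C)C(C)(C)/C=C/C(=O)[C@@H](C)/C=C(/I)C | intermediate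
21 | alkoxydimethylsulfonium chloride formed at the C1 oxygen of 20 | C[S+](C)OC[C@@H](OC(=O)CC(C)C)[C@@H](O[Si](C)(C)C(C)(C)C)C(C)(C)/C=C/C(=O)[C@@H](C)/C=C(/I)C.[Cl-] | intermediate
22 | (2S,3S,5E,8S,9E)-3-[(tert-butyldimethylsilyl)oxy]-10-iodo-4,4,8-trimethyl-1,7-dioxoundeca-5,9-dien-2-yl 3-methylbutanoate | O=C[C@@H](OC(=O)CC(C)C)[C@@H](O[Si](C)(C)C(C)(C)C)C(C)(C)/C=C/C(=O)[C@@H](C)/C=C(/I)C | intermediate
23 | (2E,5S,6R,7S,8E,10S)-5-[(tert-butyldimethylsilyl)oxy]-7-hydroxy-4,4,8,10-tetramethyl-1-oxocyclodeca-2,8-dien-6-yl 3-methylbutanoate | O[C@@H]1[C@@H](OC(=O)CC(C)C)[C@@H](O[Si](C)(C)C(C)(C)C)C(C)(C)/C=C/C(=O)[C@@H](C)/C=C/1C | intermediate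
24 | 5-[(tert-butyldimethylsilyl)oxy]-3-hydroxy-2,6,6,10-tetramethyl-9-oxotricyclo[5.3.0.0^{2,8}]decan-4-yl 3-methylbutanoate (C7 methyl syn to C5–H; configuration as in the SMILES) | O[C@@H]1[C@@H](OC(=O)CC(C)C)[C@@H](O[Si](C)(C)C(C)(C)C)C(C)(C)[C@H]2[C@@H]3[C@H](C)C(=O)[C@H]2[C@@]31C | intermediate
25 | 5-[(tert-butyldimethylsilyl)oxy]-2,6,6,10-tetramethyl-3,9-bis[(trimethylsilyl)oxy]tricyclo[5.3.0.0^{2,8}]dec-9-en-4-yl 3-methylbutanoate | C[Si](C)(C)O[C@@H]1[C@@H](OC(=O)CC(C)C)[C@@H](O[Si](C)(C)C(C)(C)C)C(C)(C)[C@H]2[C@@H]3C(C)=C(O[Si](C)(C)C)[C@H]2[C@@]31C | intermediate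
26 | dichlorocarbene adduct of 25 (1-siloxy-2,2-dichlorocyclopropane across C7–C9, CCl2 on the side of C5) | C[Si](C)(C)O[C@@H]1[C@@H](OC(=O)CC(C)C)[C@@H](O[Si](C)(C)C(C)(C)C)C(C)(C)[C@H]2[C@@H]3[C@]4(C)C(Cl)(Cl)[C@]4(O[Si](C)(C)C)[C@H]2[C@@]31C | intermediate
27 | 5-[(tert-butyldimethylsilyl)oxy]-10-chloro-3-hydroxy-2,6,6,11-tetramethyl-9-oxotricyclo[5.4.0.0^{2,8}]undec-10-en-4-yl 3-methylbutanoate | O[C@@H]1[C@@H](OC(=O)CC(C)C)[C@@H](O[Si](C)(C)C(C)(C)C)C(C)(C)[C@H]2[C@@H]3C(C)=C(Cl)C(=O)[C@H]2[C@@]31C | intermediate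
28 | 5-[(tert-butyldimethylsilyl)oxy]-3-hydroxy-2,6,6,11-tetramethyl-9-oxotricyclo[5.4.0.0^{2,8}]undecan-4-yl 3-methylbutanoate | O[C@@H]1[C@@H](OC(=O)CC(C)C)[C@@H](O[Si](C)(C)C(C)(C)C)C(C)(C)[C@H]2[C@@H]3[C@@H](C)CC(=O)[C@H]2[C@@]31C | intermediate
29 | angelic acid ((Z)-2-methylbut-2-enoic acid) | C/C=C(/C)C(=O)O | starting material
30 | (Z)-2-methylbut-2-enoic 2,4,6-trichlorobenzoic anhydride | C/C=C(/C)C(=O)OC(=O)c1c(Cl)cc(Cl)cc1Cl | intermediate
31 | 5-[(tert-butyldimethylsilyl)oxy]-2,6,6,11-tetramethyl-4-[(3-methylbutanoyl)oxy]-9-oxotricyclo[5.4.0.0^{2,8}]undecan-3-yl (Z)-2-methylbut-2-enoate | C/C=C(/C)C(=O)O[C@@H]1[C@@H](OC(=O)CC(C)C)[C@@H](O[Si](C)(C)C(C)(C)C)C(C)(C)[C@H]2[C@@H]3[C@@H](C)CC(=O)[C@H]2[C@@]31C | intermediate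
32 | CNP0323312.1, 5-hydroxy-2,6,6,11-tetramethyl-4-[(3-methylbutanoyl)oxy]-9-oxotricyclo[5.4.0.0^{2,8}]undecan-3-yl (Z)-2-methylbut-2-enoate | C/C=C(/C)C(=O)O[C@@H]1[C@@H](OC(=O)CC(C)C)[C@@H](O)C(C)(C)[C@H]2[C@@H]3[C@@H](C)CC(=O)[C@H]2[C@@]31C | target

Total step count: 20. Longest linear sequence: 18 steps (steps 1–4 and 7–20); steps 5 and 6 prepare the side fragment 12.

Steps most likely to fail

1. Step 14 (ring closure). The ten-membered (E,E)-diene ring may close slowly, and reagent control over the new carbinol may be insufficient, since Felkin addition favours the C1 epimer. Fallback: setting out from 22, the ring is closed with CrCl2/NiCl2 in DMSO without a chiral ligand, which should give mainly the C1-epimeric macrocyclic alcohol F1. Mitsunobu inversion with chloroacetic acid (PPh3, DIAD, toluene) then gives the inverted chloroacetate F2, and thiourea/NaHCO3 in ethanol removes the chloroacetyl group in the presence of the isovalerate, which comes back to the route at 23.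

2. Step 15 (photocycloaddition). Facial control may be lost, through epimerisation of the steering centre C7 beforehand or through a competing bias from C1–C3, and α-cleavage or 1,3-acyl shift of the β,γ-unsaturated ketone may compete. Fallback: setting out from 23, Luche reduction (NaBH4, CeCl3·7H2O, MeOH, −78 °C) gives the macrocyclic allylic diol F3. Copper(I)-catalysed [2+2] photocycloaddition of this non-conjugated 1,5-diene (CuOTf, Et2O, 254 nm), in which copper binds both alkenes and no carbonyl photochemistry can interfere, gives the bicyclo[2.1.1]hexanol F4. Oxidation of its less hindered ring carbinol (TEMPO, PhI(OAc)2) comes back to the route at 24.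

3. Step 17 (key step). The dichlorocyclopropane may open incompletely, or the cationic intermediate next to the cyclobutane may undergo skeletal rearrangement. Fallback: setting out from 25, Simmons–Smith cyclopropanation (Et2Zn, CH2I2, CH2Cl2) gives the siloxycyclopropane F5. One-electron oxidation with FeCl3 in DMF (β-scission of the C7–C9 bond and chlorine transfer) gives the ring-expanded β-chloro ketone F6, which DBU converts into the chlorine-free enone F7. Hydrogenation (H2, Pd/C, EtOAc) comes back to the route at 28.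

Further compounds
F1 | step 14 | C1 epimer of 23 | O[C@H]1[C@@H](OC(=O)CC(C)C)[C@@H](O[Si](C)(C)C(C)(C)C)C(C)(C)/C=C/C(=O)[C@@H](C)/C=C/1C
F2 | step 14 | chloroacetate of 23 (C1 configuration of the target) | ClCC(=O)O[C@@H]1[C@@H](OC(=O)CC(C)C)[C@@H](O[Si](C)(C)C(C)(C)C)C(C)(C)/C=C/C(=O)[C@@H](C)/C=C/1C
F3 | step 15 | C9 alcohol (allylic diol) from 23, mixture at C9 | O[C@@H]1[C@@H](OC(=O)CC(C)C)[C@@H](O[Si](C)(C)C(C)(C)C)C(C)(C)/C=C/C(O)[C@@H](C)/C=C/1C
F4 | step 15 | C9 alcohol corresponding to 24, mixture at C9 | O[C@@H]1[C@@H](OC(=O)CC(C)C)[C@@H](O[Si](C)(C)C(C)(C)C)C(C)(C)[C@H]2[C@@H]3[C@H](C)C(O)[C@H]2[C@@]31C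
F5 | step 17 | siloxycyclopropane from 25 (CH2 across C7–C9) | C[Si](C)(C)O[C@@H]1[C@@H](OC(=O)CC(C)C)[C@@H](O[Si](C)(C)C(C)(C)C)C(C)(C)[C@H]2[C@@H]3[C@]4(C)C[C@]4(O[Si](C)(C)C)[C@H]2[C@@]31C
F6 | step 17 | ring-expanded β-chloro ketone (chlorine at C7, mixture) | O[C@@H]1[C@@H](OC(=O)CC(C)C)[C@@H](O[Si](C)(C)C(C)(C)C)C(C)(C)[C@H]2[C@@H]3C(C)(Cl)CC(=O)[C@H]2[C@@]31C
F7 | step 17 | chlorine-free enone (C8=C7) | O[C@@H]1[C@@H](OC(=O)CC(C)C)[C@@H](O[Si](C)(C)C(C)(C)C)C(C)(C)[C@H]2[C@@H]3C(C)=CC(=O)[C@H]2[C@@]31C
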